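**Reading time.** The time of reading is the first setting I can turn: Sunday's flask is read at 4.0 h and Thursday's at 12 h, with different charges.

| flask | substrate | remark | time |
|---|---|---|---|
| east | 9.6 mM | run made earlier |  |
| north | 16 mM | run made earlier |  |
| Sunday's | 14 mM |  | 4.0 h |
| Thursday's | 8.0 mM |  | 12 h |

| east: time / h | east: target / % | north: time / h | north: target / % |
|---|---|---|---|
| 0.333 | 0 | 0.833 | 0 |
| 0.667 | 3 | 1.50 | 2 |
| 1.00 | 0 | 2.50 | 1 |
| 2.00 | 0 | 3.00 | 6 |
| 4.00 | 2 | 4.00 | 22 |

(each reading ± 2 percentage points)

- a reading or a percentage of target counts all its forms, free or not

- which of the two ends with the higher amount of target, in percent of the substrate charged ("neither" if they lie within 2 percentage points) (Sunday's / Thursday's / neither)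
- target at the end, in percent of the substrate charged, Sunday's
- target at the end, in percent of the substrate charged, Thursday's

**Time's effect.** By hand, if target makes more target, the odds (fraction of target over fraction of substrate) grow exponentially, so time stands in the exponent. The north run, after a lag (induction period), reads in keeping with this: target goes from 6% of the charge at 3.00 h to 22% at 4.00 h. I read a growth rate of the odds of 1.49 h⁻¹.

**Growth count.** That rate times the time comes to 5.94 for the north run at its last reading. I call this product the growth count, the number of lifetimes the odds have grown through. Working back from that scattered last reading, I read starting odds of 0.0740%.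

**Charge's effect.** By hand, if substrate and target meet in one step, the rate and so the count at a given time scale with the charge, and I hold the starting odds the same in each flask. The east run has 9.6 mM, so at 4.00 h its count is 3.57 and I expect 2.56%. It reads 2%, within the scatter of 2 percentage points, which is a loose test.

**My reckoning.** Sunday's count is 5.20, giving 11.8%. Thursday's is 8.92, larger, giving 84.6%.

**The forecast.** It says Thursday's, with 11% for Sunday's and 55% for Thursday's, both below my figures, and it warns: “Thursday's is therefore very uncertain”.

**The flask.** The result is Thursday's, with 10.4% for Sunday's and 96.9% for Thursday's, so Thursday's count of 8.92 pointed the right way, though its 84.6% fell short. At 3.60 h in Sunday's flask, substrate + target uses substrate 730 times as fast as the uncatalysed step. At that moment in Sunday's flask, the half-life of substrate by that step is 7.2 h, far shorter than the 220 d of the uncatalysed step.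

    substrate → target (k = 2.20 × 10⁻⁶ min⁻¹)
    target → over-reaction product (k = 1.70 × 10⁻⁵ min⁻¹)
    crystals ⇌ target, rate k3*(cs3 - [target]) while solid is left; crystals form when [target] > cs3 (solubility = 7.00 mM, k = 1.00 min⁻¹)
    substrate + target → 2 target (k = 2.20 M⁻¹ min⁻¹)

**Second flask.** A neighbour of Sunday's flask with 5.6 mM of substrate, read at the same 4.0 h, has a count of 2.08, which puts target at 0.589% of its charge. Computed, that neighbour holds 0.324% of target.

The readings stem from a simulated flask from invented constants.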